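The runs were generated by integration for an exercise; the scatter is artificial.

**Quick number.** If every Z that reacts takes one D, every X takes a second, and the whole D charge (the limiting reagent here) ends up bound, then X in percent of the Z charged equals the Z left minus the shortfall, 20.0%, the part of the Z charged that D cannot reach even once. That was my reply when you asked for a number and suspected that the way of charging mattered.

| setting | Sunday's | Friday's | Thursday's | Monday's | north-east | south-east | north-west | south |
|---|---|---|---|---|---|---|---|---|
| Z | 0.40 M | 0.40 M | 0.40 M | 0.60 M | 0.40 M | 0.40 M | 0.40 M | 0.40 M (fed, over 8.0 d) |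
| D | 0.32 M | 0.45 M | 0.70 M | 0.32 M | 0.320 M (fed, over 8.0 d) | 0.320 M (in portions, 5, over 8.0 d) | 0.320 M | 0.320 M |
| remark | run made earlier | run made earlier | run made earlier | run made earlier | all else is in the flask from the start; the feed brings no volume worth counting | first portion at the start, last at 8.0 d | everything together at the start | all else is in the flask from the start; the feed brings no volume worth counting |
| time |  |  |  |  | 20 d | 20 d | 20 d | 20 d |

* the best flask by amount of X, in percent of the Z charged; "all alike" if 1.5 percentage points covers them all (north-east / south-east / north-west / south / all alike)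
* amount of X at the end, in percent of the Z charged, north-east
* amount of X at the end, in percent of the Z charged, south-east
* amount of X at the end, in percent of the Z charged, north-west
* amount of X at the end, in percent of the Z charged, south

**Runs so far.**

- Sunday's (time / d: X / %, Z / %): 0.625: 22, 40; 1.67: 20, 42; 3.00: 24, 42; 5.00: 21, 42; 8.00: 20, 43; 10.0: 23, 45; 12.0: 21, 41
- Friday's (time / d: X / %, Z / %): 1.25: 36, 23; 2.08: 38, 27; 3.00: 39, 24; 5.00: 37, 27; 6.00: 35, 25; 10.0: 37, 25; 15.0: 32, 28
- Thursday's (time / d: X / %, Z / %): 2.50: 72, 2; 5.00: 71, 0; 6.00: 71, 0; 10.0: 76, 0; 12.0: 73, 0; 15.0: 72, 1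
- Monday's (time / d: X / %, Z / %): 1.25: 12, 57; 4.00: 11, 59; 8.00: 11, 59; 12.0: 12, 56; 15.0: 12, 61

(scatter of a reading: 1.5 percentage points)



Sunday's Z averaged 42.1%, so the rule gave X 22.1%, and the readings averaged 21.6%. Monday had another charge of Z. Its shortfall was 46.7%, its Z averaged 58.4%, and the rule gave 11.7% against a reading of 11.6%.

**My commitment.** North-west repeats Sunday's charge, so I put it at 22.1%. South, north-east and south-east needed a Z left that no run showed, so there the rule gave me a relation and no number: at this charge, with the whole of D bound, the flask keeping more Z holds more X.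

**The forecast.** It stood at 38% for south, 36% for north-east, 32% for south-east and 21.5% for north-west, with south as best. One ground was “Steady D feed keeps D tiny”. By my rule, its north-east figure required that flask to keep 56.0% of its Z.

**The flasks.** South led with 30.1% X, then came north-west at 22.3%, south-east at 8.55% and north-east at 4.12%.

    D + G → X + E (k = 7.70 × 10⁻⁴ M⁻¹ s⁻¹)
    G → L (k = 4.80 × 10⁻⁵ s⁻¹)
    Z + D → G + E (k = 5.40 × 10⁻⁴ M⁻¹ s⁻¹)

**The shortfall again.** North-east averaged 0.00363 M of D over its 8.0 d feed and ended with 24.1% of its Z and 0% of its D unbound, so the shortfall put X at 4.10%. Because G turned into L, south's lead over north-east stood at 26 percentage points instead of 13 points. The neighbour of south charged with 1.0 M of Z has a shortfall of 68.0%, and its 79.8% of Z left gives 11.8% of X.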